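**Plan**
1. Cuts: (a) the sp2–sp3 bond between the chain-bearing carbocycle carbon and the first chain CH2 (B-alkyl Suzuki coupling of an enol triflate); (b) inside the carbocycle, once that carbon is taken back to a ketone, the bond between the methyl-bearing carbon and its ring CH2 neighbour; (c) in the chromene, the aryl–O bond and the C4–aryl bond.
2. Enabling feature: the chain-bearing ring carbon lies between the quaternary CMe2 carbon and the methyl-bearing carbon. As C=O it can enolise only toward the latter, so the acyclic isomer 4,4-dimethylhept-6-en-3-one can only fold its ethyl α-carbon onto the terminal olefin carbon (six-membered ring, CMe2 in the tether). The same lock then gives a single enol triflate, which places the tetrasubstituted ring olefin.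
3. Forward: carbocycle first (acid → olefinic ketone → cyclohexanone → enol triflate). In parallel, the chromene from geraniol (tertiary carbinol → aryl alkyne → Z-olefin → pyran ring by C–O coupling), then its prenyl end is turned into a diene. Hydroboration and Suzuki coupling join the halves; desilylation ends the route.
4. Stereochemistry: the only stereocentre (chromene C2, S) comes from Sharpless epoxidation of geraniol with L-(+)-diethyl tartrate, and its C–O bond is never broken afterwards. The E trisubstituted olefin is that of geraniol; SeO2 functionalises its E-methyl group.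

Key step: step 2

Remark: the stereocentre formed in step 2 is racemic and is erased in step 3, so it needs no control; compounds 1, 5 and 9 are taken as purchasable.

**Step 1**
Reactants: 1 2,2-dimethylpent-4-enoic acid
Product: 2 4,4-dimethylhept-6-en-3-one
Conditions: EtLi (2.2 equiv), Et2O, 0 °C to rt; then H2O
Reagents that add atoms: ethyllithium, [Li]CC
Why: A carboxylic acid takes up two equivalents of an alkyllithium (ketone synthesis from a lithium carboxylate) to give a dilithium gem-diolate that is stable until hydrolysis, so the ketone cannot over-add, and the quaternary α-carbon rules out α-deprotonation.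

**Step 2**
Reactants: 2 4,4-dimethylhept-6-en-3-one
Product: 3 2,2,6-trimethylcyclohexan-1-one (racemic)
Conditions: PdCl2(MeCN)2 (10 mol%), CuCl2 (30 mol%), HCl (10 mol%), dioxane, 70 °C, sealed tube
Reagents that add atoms: none
Why: PdCl2(MeCN)2 (divalent palladium) binds the terminal olefin, and the enol of the ethyl ketone, the only enol 2 can form because its other α-carbon is quaternary, attacks the terminal olefin carbon anti to the metal, which makes the ring bond between the future methyl-bearing carbon and its CH2 neighbour and leaves a secondary alkylpalladium; the metal then walks by β-hydride elimination and re-addition to the α-carbon, HCl cleaves the palladium enolate to release the ketone, and CuCl2 returns any zerovalent palladium to the divalent state. The closest known reaction type is the palladium-catalysed intramolecular hydroalkylation of unactivated olefins by alkyl 3-butenyl ketones, a class to which 2 belongs. The six-membered ring closes in the 6-endo-trig mode at the olefin with the enol double bond inside the ring (6-enolendo). The one new stereocentre, the methyl-bearing ring carbon, forms racemic and needs no control because it becomes sp2 in step 3. The step needs attack at the terminal and not the internal olefin carbon: the 5-exo alternative would place the enol double bond inside a five-membered transition state and is geometrically disfavoured, while the gem-dimethyl group blocks the other enol and favours the folded conformer (Thorpe–Ingold effect).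

**Step 3**
Reactants: 3 2,2,6-trimethylcyclohexan-1-one
Product: 4 2,6,6-trimethylcyclohex-1-en-1-yl trifluoromethanesulfonate
Conditions: LiN(iPr)2 (1.2 equiv), THF, −78 to 0 °C; PhNTf2, 0 °C to rt; then H2O
Reagents that add atoms: N-phenylbis(trifluoromethanesulfonimide), O=S(=O)(N(c1ccccc1)S(=O)(=O)C(F)(F)F)C(F)(F)F
Why: Ketone 3 has a single α-hydrogen site, so deprotonation gives one tetrasubstituted enolate whose O-sulfonylation (enol triflate formation) fixes the ring double bond between the future chain-bearing carbon and the methyl-bearing carbon and erases the racemic stereocentre.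

**Step 4**
Reactants: 5 geraniol
Product: 6 (2S,3S)-2,3-epoxygeraniol
Conditions: Ti(OiPr)4 (5 mol%), L-(+)-diethyl tartrate (7 mol%), t-BuOOH, 4 Å molecular sieves, CH2Cl2, −20 °C
Reagents that add atoms: tert-butyl hydroperoxide, CC(C)(C)OO
Why: Sharpless asymmetric epoxidation of the E allylic alcohol with the L-(+)-tartrate–titanium catalyst oxidises only the 2,3-olefin and on the face that gives the (2S,3S) epoxide, which sets the tertiary C–O stereocentre that becomes chromene C2.

**Step 5**
Reactants: 6 (2S,3S)-2,3-epoxygeraniol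
Product: 7 (2R,3S)-2-(chloromethyl)-3-methyl-3-(4-methylpent-3-en-1-yl)oxirane
Conditions: PPh3, CCl4, NaHCO3, reflux
Reagents that add atoms: tetrachloromethane, ClC(Cl)(Cl)Cl
Why: Appel chlorination replaces the primary hydroxyl by chloride under neutral conditions with the epoxide untouched, and no stereocentre takes part (the descriptor at C2 changes only through CIP priorities).

**Step 6**
Reactants: 7 (2R,3S)-2-(chloromethyl)-3-methyl-3-(4-methylpent-3-en-1-yl)oxirane
Product: 8 (S)-3,7-dimethyloct-6-en-1-yn-3-ol
Conditions: n-BuLi (3.3 equiv), THF, −78 to −30 °C; then H2O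
Reagents that add atoms: none
Why: Base-induced fragmentation of a 2,3-epoxy chloride (deprotonation at CH2Cl, β-elimination that opens the epoxide at its C2–O bond, then loss of HCl from the chlorovinyl alkoxide) gives the terminal propargylic alcohol, and the tertiary centre stays S because its C–O bond is never cleaved.

**Step 7**
Reactants: 9 4-bromo-3-iodophenol
Product: 10 (4-bromo-3-iodophenoxy)triisopropylsilane
Conditions: iPr3SiCl, imidazole, DMF, rt
Reagents that add atoms: chlorotriisopropylsilane, CC(C)[Si](Cl)(C(C)C)C(C)C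
Why: Silylation of the phenol gives a bulky aryl silyl ether that survives amine bases, hydrogenation, carbonate and ylides and is removed by fluoride at the end.

**Step 8**
Reactants: 8 (S)-3,7-dimethyloct-6-en-1-yn-3-ol; 10 (4-bromo-3-iodophenoxy)triisopropylsilane
Product: 11 (S)-1-{2-bromo-5-[(triisopropylsilyl)oxy]phenyl}-3,7-dimethyloct-6-en-1-yn-3-ol
Conditions: Pd(PPh3)2Cl2 (2 mol%), CuI (4 mol%), Et3N, THF, rt
Reagents that add atoms: none
Why: Sonogashira coupling occurs at the C–I bond much faster than at C–Br at room temperature, so the alkyne enters meta to the silyloxy group, the ortho bromide is kept for ring closure, and the free tertiary alcohol is tolerated.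

**Step 9**
Reactants: 11 (S)-1-{2-bromo-5-[(triisopropylsilyl)oxy]phenyl}-3,7-dimethyloct-6-en-1-yn-3-ol
Product: 12 (S,Z)-1-{2-bromo-5-[(triisopropylsilyl)oxy]phenyl}-3,7-dimethylocta-1,6-dien-3-ol
Conditions: H2 (1 atm), Pd/CaCO3 poisoned with Pb(OAc)2, quinoline, EtOAc, rt
Reagents that add atoms: none
Why: Lindlar semihydrogenation adds H2 syn on the poisoned palladium surface to give the Z olefin, the geometry that brings the tertiary hydroxyl next to the aryl bromide, and leaves the trisubstituted olefin and the C–Br bond intact.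

**Step 10**
Reactants: 12 (S,Z)-1-{2-bromo-5-[(triisopropylsilyl)oxy]phenyl}-3,7-dimethylocta-1,6-dien-3-ol
Product: 13 (S)-triisopropyl{[2-methyl-2-(4-methylpent-3-en-1-yl)-2H-chromen-6-yl]oxy}silane
Conditions: Pd(OAc)2 (3 mol%), racemic 2-(di-tert-butylphosphino)-1,1'-binaphthyl (4 mol%), Cs2CO3, toluene, 80 °C
Reagents that add atoms: none
Why: Palladium-catalysed intramolecular aryl etherification (C–O cross-coupling) with a bulky di-tert-butylphosphine closes the pyran ring; the tertiary alkoxide has no hydrogen on the carbinol carbon, so C–O reductive elimination is the open path, and the stereocentre is retained because only its O–H bond reacts.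

**Step 11**
Reactants: 13 (S)-triisopropyl{[2-methyl-2-(4-methylpent-3-en-1-yl)-2H-chromen-6-yl]oxy}silane
Product: 15 (S,E)-2-methyl-5-{2-methyl-6-[(triisopropylsilyl)oxy]-2H-chromen-2-yl}pent-2-enal, via allylic alcohol 14 (not isolated)
Conditions: SeO2 (0.3 equiv), t-BuOOH, salicylic acid (cat.), CH2Cl2, rt; filtration, then MnO2, CH2Cl2, rt
Reagents that add atoms: selenium dioxide, O=[Se]=O; tert-butyl hydroperoxide, CC(C)(C)OO
Why: SeO2/t-BuOOH allylic oxidation (ene reaction then 2,3-sigmatropic shift) attacks the E-methyl group of the gem-dimethyl olefin selectively, and MnO2 then oxidises only the allylic alcohol, so the E enal forms with the chromene and silyl ether untouched.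

**Step 12**
Reactants: 15 (S,E)-2-methyl-5-{2-methyl-6-[(triisopropylsilyl)oxy]-2H-chromen-2-yl}pent-2-enal
Product: 16 (S,E)-triisopropyl{[2-methyl-2-(4-methylhexa-3,5-dien-1-yl)-2H-chromen-6-yl]oxy}silane
Conditions: Ph3PCH3Br, KN(SiMe3)2, THF, 0 °C to rt
Reagents that add atoms: methyltriphenylphosphonium bromide, C[P+](c1ccccc1)(c1ccccc1)c1ccccc1.[Br-]
Why: Wittig methylenation with the non-stabilised ylide adds 1,2 to the enal and gives the terminal diene without changing the geometry of the trisubstituted olefin.

**Step 13**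
Reactants: 16 (S,E)-triisopropyl{[2-methyl-2-(4-methylhexa-3,5-dien-1-yl)-2H-chromen-6-yl]oxy}silane; 4 2,6,6-trimethylcyclohex-1-en-1-yl trifluoromethanesulfonate
Product: 18 (S)-triisopropyl({2-methyl-2-[(3E)-4-methyl-6-(2,6,6-trimethylcyclohex-1-en-1-yl)hex-3-en-1-yl]-2H-chromen-6-yl}oxy)silane, via alkylborane 17 (not isolated)
Conditions: 9-borabicyclo[3.3.1]nonane (1.1 equiv), THF, 0 °C to rt; then 4, PdCl2(dppf)·CH2Cl2 (5 mol%), AsPh3 (5 mol%), Cs2CO3, DMF/THF/H2O, 50 °C
Reagents that add atoms: none
Why: 9-Borabicyclo[3.3.1]nonane hydroborates the monosubstituted diene terminus at its CH2 carbon far faster than the trisubstituted or chromene olefin, and the primary alkylborane then undergoes B-alkyl Suzuki–Miyaura coupling with the hindered enol triflate, which forms the sp2–sp3 bond with the tetrasubstituted olefin fixed in place.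

**Step 14**
Reactants: 18 (S)-triisopropyl({2-methyl-2-[(3E)-4-methyl-6-(2,6,6-trimethylcyclohex-1-en-1-yl)hex-3-en-1-yl]-2H-chromen-6-yl}oxy)silane
Product: 19 (S)-2-methyl-2-[(3E)-4-methyl-6-(2,6,6-trimethylcyclohex-1-en-1-yl)hex-3-en-1-yl]-2H-chromen-6-ol
Conditions: Bu4NF, THF, 0 °C
Reagents that add atoms: none
Why: Fluoride cleaves the Si–O bond of the aryl silyl ether (desilylation) under conditions that leave the chromene and both chain olefins unchanged and give the free phenol.

**Compound list**
1 | 2,2-dimethylpent-4-enoic acid | C=CCC(C)(C)C(=O)O | starting material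
2 | 4,4-dimethylhept-6-en-3-one | CCC(=O)C(C)(C)CC=C | intermediate
3 | 2,2,6-trimethylcyclohexan-1-one (racemic) | CC1CCCC(C)(C)C1=O | intermediate
4 | 2,6,6-trimethylcyclohex-1-en-1-yl trifluoromethanesulfonate | CC1=C(OS(=O)(=O)C(F)(F)F)C(C)(C)CCC1 | intermediate
5 | geraniol, (E)-3,7-dimethylocta-2,6-dien-1-ol | CC(C)=CCC/C(C)=C/CO | starting material
6 | (2S,3S)-2,3-epoxygeraniol | OC[C@@H]1O[C@@]1(C)CCC=C(C)C | intermediate
7 | (2R,3S)-2-(chloromethyl)-3-methyl-3-(4-methylpent-3-en-1-yl)oxirane | ClC[C@@H]1O[C@@]1(C)CCC=C(C)C | intermediate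
8 | (S)-3,7-dimethyloct-6-en-1-yn-3-ol | C#C[C@@](C)(O)CCC=C(C)C | intermediate
9 | 4-bromo-3-iodophenol | Oc1ccc(Br)c(I)c1 | starting material
10 | (4-bromo-3-iodophenoxy)triisopropylsilane | CC(C)[Si](Oc1ccc(Br)c(I)c1)(C(C)C)C(C)C | intermediate
11 | (S)-1-{2-bromo-5-[(triisopropylsilyl)oxy]phenyl}-3,7-dimethyloct-6-en-1-yn-3-ol | CC(C)=CCC[C@](C)(O)C#Cc1cc(O[Si](C(C)C)(C(C)C)C(C)C)ccc1Br | intermediate
12 | (S,Z)-1-{2-bromo-5-[(triisopropylsilyl)oxy]phenyl}-3,7-dimethylocta-1,6-dien-3-ol | CC(C)=CCC[C@](C)(O)/C=C\c1cc(O[Si](C(C)C)(C(C)C)C(C)C)ccc1Br | intermediate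
13 | (S)-triisopropyl{[2-methyl-2-(4-methylpent-3-en-1-yl)-2H-chromen-6-yl]oxy}silane | CC(C)=CCC[C@@]1(C)C=Cc2cc(O[Si](C(C)C)(C(C)C)C(C)C)ccc2O1 | intermediate
14 | (S,E)-2-methyl-5-{2-methyl-6-[(triisopropylsilyl)oxy]-2H-chromen-2-yl}pent-2-en-1-ol | OC/C(C)=C/CC[C@@]1(C)C=Cc2cc(O[Si](C(C)C)(C(C)C)C(C)C)ccc2O1 | intermediate
15 | (S,E)-2-methyl-5-{2-methyl-6-[(triisopropylsilyl)oxy]-2H-chromen-2-yl}pent-2-enal | O=C/C(C)=C/CC[C@@]1(C)C=Cc2cc(O[Si](C(C)C)(C(C)C)C(C)C)ccc2O1 | intermediate
16 | (S,E)-triisopropyl{[2-methyl-2-(4-methylhexa-3,5-dien-1-yl)-2H-chromen-6-yl]oxy}silane | C=C/C(C)=C/CC[C@@]1(C)C=Cc2cc(O[Si](C(C)C)(C(C)C)C(C)C)ccc2O1 | intermediate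
17 | 9-[(3E)-3-methyl-6-{(2S)-2-methyl-6-[(triisopropylsilyl)oxy]-2H-chromen-2-yl}hex-3-en-1-yl]-9-borabicyclo[3.3.1]nonane | B1(CC/C(C)=C/CC[C@@]3(C)C=Cc4cc(O[Si](C(C)C)(C(C)C)C(C)C)ccc4O3)C2CCCC1CCC2 | intermediate
18 | (S)-triisopropyl({2-methyl-2-[(3E)-4-methyl-6-(2,6,6-trimethylcyclohex-1-en-1-yl)hex-3-en-1-yl]-2H-chromen-6-yl}oxy)silane | CC1=C(CC/C(C)=C/CC[C@@]2(C)C=Cc3cc(O[Si](C(C)C)(C(C)C)C(C)C)ccc3O2)C(C)(C)CCC1 | intermediate
19 | (S)-2-methyl-2-[(3E)-4-methyl-6-(2,6,6-trimethylcyclohex-1-en-1-yl)hex-3-en-1-yl]-2H-chromen-6-ol | CC1=C(CC/C(C)=C/CC[C@@]2(C)C=Cc3cc(O)ccc3O2)C(C)(C)CCC1 | target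

**Count**
Total steps: 14. Longest linear sequence: 10 (steps 4, 5, 6, 8, 9, 10, 11, 12, 13, 14).

**Steps most likely to fail**

Step 2. The cyclisation may stall through migration of the terminal double bond into the chain by a palladium hydride, or through loss of the catalyst as zerovalent palladium. The same ring bond would then be made by polar chemistry, setting out from 2 and coming back at 3. Radical-chain anti-Markovnikov addition of HBr to 2 (HBr, dibenzoyl peroxide, pentane, 0 °C, light) should give 7-bromo-4,4-dimethylheptan-3-one F1. LiN(iPr)2 in THF (−78 °C to rt) should then close the ring by 6-(enolendo)-exo-tet C-alkylation of the only possible enolate to give 3.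

Step 10. C–O reductive elimination from the arylpalladium alkoxide may be slow, so that hydrodebromination or ionisation of the tertiary allylic alcohol takes over. The pyran ring would then be built in the other order, ether first and the C3=C4 olefin last, setting out from geraniol 5 and coming back at 13. Geraniol with ClCO2Me and pyridine gives geranyl methyl carbonate F2. 2,5-Dihydroxybenzaldehyde is silylated at its free 5-hydroxyl (iPr3SiCl, imidazole) to give 2-hydroxy-5-[(triisopropylsilyl)oxy]benzaldehyde F3. Palladium-catalysed asymmetric O-allylation of the Tsuji–Trost type (Pd2(dba)3·CHCl3 with the C2-symmetric bis(2-diphenylphosphinobenzamide) ligand of trans-1,2-diaminocyclohexane) joins F2 and F3 at the tertiary carbon to give (S)-2-[(3,7-dimethylocta-1,6-dien-3-yl)oxy]-5-[(triisopropylsilyl)oxy]benzaldehyde F4. The ligand antipode that gives the S ether would be identified by comparing the final 13 with 13 from the main route. Wittig methylenation gives (S)-{4-[(3,7-dimethylocta-1,6-dien-3-yl)oxy]-3-vinylphenoxy}triisopropylsilane F5. Ring-closing metathesis of its two vinyl groups with the second-generation Grubbs catalyst (CH2Cl2, 40 °C) gives 13.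

Step 13. Transfer of the bulky alkyl group from boron to the hindered alkenylpalladium may be too slow, so that protodeboronation and β-hydride elimination win. The alkyl group would then be delivered from zinc, setting out from 16 and coming back at 18. Hydroboration of 16 as in step 13 (via 17) followed by oxidation with NaBO3·4H2O in THF/H2O gives (S,E)-3-methyl-6-{2-methyl-6-[(triisopropylsilyl)oxy]-2H-chromen-2-yl}hex-3-en-1-ol F6. I2, PPh3 and imidazole convert it into (S,E)-{[2-(6-iodo-4-methylhex-3-en-1-yl)-2-methyl-2H-chromen-6-yl]oxy}triisopropylsilane F7. Zinc dust with LiCl in THF gives the alkylzinc iodide F8. Negishi coupling of F8 with 4 (Pd(PPh3)4, THF/N-methylpyrrolidone, 60 °C) gives 18. This fallback does not help if the hydroboration itself is unselective on the diene.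

**Further compounds**
F1 | step 2 | 7-bromo-4,4-dimethylheptan-3-one | CCC(=O)C(C)(C)CCCBr
F2 | step 10 | geranyl methyl carbonate | CC(C)=CCC/C(C)=C/COC(=O)OC
F3 | step 10 | 2-hydroxy-5-[(triisopropylsilyl)oxy]benzaldehyde | O=Cc1cc(O[Si](C(C)C)(C(C)C)C(C)C)ccc1O
F4 | step 10 | (S)-2-[(3,7-dimethylocta-1,6-dien-3-yl)oxy]-5-[(triisopropylsilyl)oxy]benzaldehyde | C=C[C@](C)(CCC=C(C)C)Oc1ccc(O[Si](C(C)C)(C(C)C)C(C)C)cc1C=O
F5 | step 10 | (S)-{4-[(3,7-dimethylocta-1,6-dien-3-yl)oxy]-3-vinylphenoxy}triisopropylsilane | C=C[C@](C)(CCC=C(C)C)Oc1ccc(O[Si](C(C)C)(C(C)C)C(C)C)cc1C=C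
F6 | step 13 | (S,E)-3-methyl-6-{2-methyl-6-[(triisopropylsilyl)oxy]-2H-chromen-2-yl}hex-3-en-1-ol | OCC/C(C)=C/CC[C@@]1(C)C=Cc2cc(O[Si](C(C)C)(C(C)C)C(C)C)ccc2O1
F7 | step 13 | (S,E)-{[2-(6-iodo-4-methylhex-3-en-1-yl)-2-methyl-2H-chromen-6-yl]oxy}triisopropylsilane | ICC/C(C)=C/CC[C@@]1(C)C=Cc2cc(O[Si](C(C)C)(C(C)C)C(C)C)ccc2O1
F8 | step 13 | (S,E)-(3-methyl-6-{2-methyl-6-[(triisopropylsilyl)oxy]-2H-chromen-2-yl}hex-3-en-1-yl)zinc iodide | I[Zn]CC/C(C)=C/CC[C@@]1(C)C=Cc2cc(O[Si](C(C)C)(C(C)C)C(C)C)ccc2O1
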